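## Retrosynthetic overview

1. Integric acid ⇐ 7-allyl enone acid: the C7 propenal comes from allyl → CH2CHO → α-methylenation, and the C4 carboxyl from a C4 ketone by methoxymethylene Wittig, hydrolysis and oxidation.
2. The Δ9(10)-8-one and the C7 allyl group come from the C8 silyl enol ether of a cis-fused Diels–Alder adduct (Tsuji allylation, then dehydrogenation).
3. Key disconnection: Diels–Alder of 2-silyloxybutadiene with an (R)-4-acyloxy-2-methylcyclohex-2-enone, anti to the C1 ester, forming ring B and the quaternary C5.
4. The dienophile comes from RCM of a dienone built on (R)-5-oxotetrahydrofuran-2-carboxylic acid (the D-glutamic acid lactone, which supplies C1). The side-chain acid, from (R)-3-bromo-2-methylpropan-1-ol, is attached before RCM and doubles as the C1 protecting group.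
5. Ring order: ring A (RCM), then ring B (Diels–Alder); C4 and C7 are set last under substrate control.

Assumption: eremophilane numbering is used for the decalin (C1 = ester carbinol, C4 = CO2H carbon, C5 = quaternary methyl carbon, C7 = propenal carbon, C8 = ketone, C9=C10 = enone); β means the face of the C5 methyl. The target is (1R,4S,5R,7S) with a (2E,4S) side chain.

## Route

**Step 1**
Reactants: 1, (R)-3-bromo-2-methylpropan-1-ol
Product: 2, (S)-2-methylhexan-1-ol
Conditions: n-PrMgCl (3 equiv), Li2CuCl4 (5 mol %), THF, −78 → 0 °C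
Reagents that add atoms: n-propylmagnesium chloride, CCC[Mg]Cl
Why: Kochi Cu-catalysed sp3–sp3 coupling at the primary bromide (the first equivalent of Grignard only deprotonates the OH); the stereocentre is untouched and R→S is only a CIP priority change.

**Step 2**
Reactants: 2, (S)-2-methylhexan-1-ol
Product: 3, (S)-2-methylhexanal
Conditions: TEMPO (cat.), PhI(OAc)2, CH2Cl2, rt; used crude
Reagents that add atoms: none
Why: TEMPO/BAIB oxidation is non-basic, so the α-stereocentre does not racemise.

**Step 3**
Reactants: 3, (S)-2-methylhexanal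
Product: 4, ethyl (2E,4S)-2,4-dimethyloct-2-enoate
Conditions: Ph3P=C(Me)CO2Et, CH2Cl2, rt
Reagents that add atoms: ethyl 2-(triphenylphosphoranylidene)propanoate, CCOC(=O)C(C)=P(c1ccccc1)(c1ccccc1)c1ccccc1
Why: Wittig olefination with a stabilised ylide gives the (E)-trisubstituted enoate without epimerising the adjacent centre.

**Step 4**
Reactants: 4, ethyl (2E,4S)-2,4-dimethyloct-2-enoate
Product: 5, (2E,4S)-2,4-dimethyloct-2-enoic acid
Conditions: LiOH, THF/MeOH/H2O, 40 °C; then H3O+
Reagents that add atoms: lithium hydroxide/water, [Li+].[OH-]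
Why: Plain saponification; the γ-stereocentre and alkene geometry are not affected.

**Step 5**
Reactants: 6, (R)-5-oxotetrahydrofuran-2-carboxylic acid
Product: 7, (R)-5-(hydroxymethyl)dihydrofuran-2(3H)-one
Conditions: BH3·SMe2, THF, 0 °C → rt
Reagents that add atoms: none
Why: Borane reduces the carboxylic acid chemoselectively in the presence of the lactone.

**Step 6**
Reactants: 7, (R)-5-(hydroxymethyl)dihydrofuran-2(3H)-one
Product: 8, (R)-5-oxotetrahydrofuran-2-carbaldehyde
Conditions: Dess–Martin periodinane, NaHCO3, CH2Cl2, rt; used directly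
Reagents that add atoms: none
Why: Neutral Dess–Martin oxidation avoids epimerising the α-acyloxy aldehyde.

**Step 7**
Reactants: 8, (R)-5-oxotetrahydrofuran-2-carbaldehyde
Product: 9, (R)-5-vinyldihydrofuran-2(3H)-one
Conditions: CH2I2, Zn, Ti(OiPr)4, THF, rt
Reagents that add atoms: diiodomethane, ICI
Why: Takai methylenation is non-basic and aldehyde-selective, so the stereocentre and the lactone survive.

**Step 8**
Reactants: 9, (R)-5-vinyldihydrofuran-2(3H)-one
Product: 10, (R)-5-hydroxy-2-methylhepta-1,6-dien-3-one (in equilibrium with its lactol)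
Conditions: CH2=C(Me)Li (1.05 equiv, from 2-bromopropene and t-BuLi), THF, −78 °C; AcOH quench at −78 °C
Reagents that add atoms: isopropenyllithium, [Li]C(C)=C
Why: Organolithium mono-addition to a γ-lactone; the lithium lactolate is stable at −78 °C, so the isopropenyl ketone is only released on quench.

**Step 9**
Reactants: 10, (R)-5-hydroxy-2-methylhepta-1,6-dien-3-one; 5, (2E,4S)-2,4-dimethyloct-2-enoic acid
Product: 11, (3R)-6-methyl-5-oxohepta-1,6-dien-3-yl (2E,4S)-2,4-dimethyloct-2-enoate
Conditions: 5, 2,4,6-Cl3C6H2COCl, Et3N, THF; then 10, DMAP, toluene, rt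
Reagents that add atoms: none
Why: Yamaguchi esterification of an unhindered secondary alcohol with retention (C–O bond untouched); the natural acyl group then serves as the C1 protecting group for the rest of the route.

**Step 10**
Reactants: 11
Product: 12, (1R)-3-methyl-4-oxocyclohex-2-en-1-yl (2E,4S)-2,4-dimethyloct-2-enoate
Conditions: Grubbs II (5 mol %), CH2Cl2, 40 °C
Reagents that add atoms: none
Why: Ring-closing metathesis of the vinyl and methacryloyl alkenes gives the 2-methylcyclohexenone (ring A); the hindered trisubstituted side-chain enoate is inert.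

**Step 11**
Reactants: 13, methyl vinyl ketone
Product: 14, 2-(tert-butyldimethylsilyloxy)buta-1,3-diene
Conditions: TBSOTf, Et3N, Et2O, 0 °C
Reagents that add atoms: tert-butyldimethylsilyl triflate, CC(C)(C)[Si](C)(C)OS(=O)(=O)C(F)(F)F
Why: Soft enolisation and O-silylation of the methyl ketone gives the 2-silyloxydiene.

**Step 12**
Reactants: 12; 14
Product: 15, cis-fused adduct: 1β-acyloxy-5β-methyl-10β-H decalin-4-one carrying a C7=C8 TBS enol ether
Conditions: EtAlCl2 (1.2 equiv), toluene, −20 °C → rt
Reagents that add atoms: none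
Why: Lewis-acid-promoted Diels–Alder: the diene's nucleophilic CH2 bonds to the enone β-carbon ("para" regiochemistry, oxygen at C8) and the diene adds anti to the adjacent C1 acyloxy group, so the purchased C1 centre sets quaternary C5 with the methyl cis to the C1 oxygen (the cis-fused C10–H is only temporary).

**Step 13**
Reactants: 15
Product: 16, C4 methoxymethylene derivative of 15 (E/Z mixture, inconsequential)
Conditions: [Ph3PCH2OMe]Cl, KHMDS, THF, 0 °C → rt
Reagents that add atoms: (methoxymethylene)triphenylphosphorane, COC=P(c1ccccc1)(c1ccccc1)c1ccccc1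
Why: Wittig methoxymethylenation at the only free ketone (C8 is masked as its TBS enol ether) brings in C15 at aldehyde oxidation level without creating a stereocentre yet.

**Step 14**
Reactants: 16
Product: 17, 7-allyl-8-ketone (C7 epimer mixture)
Conditions: Pd2(dba)3 (2.5 mol %), dppe, diallyl carbonate, Bu4N[Ph3SiF2] (TBAT), THF, rt
Reagents that add atoms: diallyl carbonate, C=CCOC(=O)OCC=C
Why: Tsuji–Trost allylation of the silyl enol ether places the allyl group regiospecifically at C7 (C1 is not allylic at this stage, so the ester is safe from Pd(0)); C7 configuration is set thermodynamically later.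

**Step 15**
Reactants: 17
Product: 18, 7-allyl-Δ9(10)-8-one
Conditions: LDA (1.05 equiv), THF, −78 °C; then PhS(Cl)=N-t-Bu, −78 °C
Reagents that add atoms: none
Why: Kinetic deprotonation at the unsubstituted C9 followed by Mukaiyama dehydrogenation (sulfinimidoyl chloride, syn-elimination of the C10–H) gives the enone and erases the temporary C10 centre.

**Step 16**
Reactants: 18
Product: 19, 4β-formyl-7α-allyl enone
Conditions: 1 M HCl, THF, 0 °C → rt
Reagents that add atoms: water, O
Why: Enol ether hydrolysis: with C10 trigonal, ring A is a chair with the C5 methyl axial, so kinetic axial protonation of C4 comes from the α face (anti to the methyl and the axial 1β-ester) and gives the equatorial 4β-CHO, while C7 settles as the equatorial 7α-allyl epimer.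

**Step 17**
Reactants: 19
Product: 20, 4β-carboxylic acid
Conditions: NaClO2, NaH2PO4, 2-methyl-2-butene, t-BuOH/H2O, rt (run immediately after step 16)
Reagents that add atoms: sodium chlorite, [Na+].[O-]Cl=O
Why: Pinnick oxidation under buffered conditions converts the epimerisable aldehyde into the configurationally stable acid; the scavenger protects the alkenes.

**Step 18**
Reactants: 20
Product: 21, 7α-(2-oxoethyl) enone acid
Conditions: OsO4 (2 mol %), NaIO4, 2,6-lutidine, dioxane/H2O, rt
Reagents that add atoms: osmium tetroxide, O=[Os](=O)(=O)=O; sodium periodate, [Na+].[O-]I(=O)(=O)=O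
Why: Lemieux–Johnson cleavage takes the electron-rich terminal alkene in preference to the two electron-poor, hindered trisubstituted alkenes (enone and side-chain enoate).

**Step 19**
Reactants: 21
Product: 22, integric acid
Conditions: Eschenmoser's salt (CH2=NMe2+ I−), Et3N, CH2Cl2, rt
Reagents that add atoms: Eschenmoser's salt, C=[N+](C)C.[I-]
Why: Mannich reaction of the aldehyde and β-elimination of Me2NH (aldehyde α-methylenation) gives the 2-substituted propenal, and the epimerisable C7 ends as the equatorial epimer trans to the C5 methyl, which is the natural configuration.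

## Compound list

1 | (R)-3-bromo-2-methylpropan-1-ol | OC[C@@H](C)CBr | starting material
2 | (S)-2-methylhexan-1-ol | OC[C@@H](C)CCCC | intermediate
3 | (S)-2-methylhexanal | O=C[C@@H](C)CCCC | intermediate
4 | ethyl (2E,4S)-2,4-dimethyloct-2-enoate | CCOC(=O)/C(C)=C/[C@@H](C)CCCC | intermediate
5 | (2E,4S)-2,4-dimethyloct-2-enoic acid | OC(=O)/C(C)=C/[C@@H](C)CCCC | intermediate
6 | (R)-5-oxotetrahydrofuran-2-carboxylic acid | OC(=O)[C@H]1CCC(=O)O1 | starting material
7 | (R)-5-(hydroxymethyl)dihydrofuran-2(3H)-one | OC[C@H]1CCC(=O)O1 | intermediate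
8 | (R)-5-oxotetrahydrofuran-2-carbaldehyde | O=C[C@H]1CCC(=O)O1 | intermediate
9 | (R)-5-vinyldihydrofuran-2(3H)-one | C=C[C@H]1CCC(=O)O1 | intermediate
10 | (R)-5-hydroxy-2-methylhepta-1,6-dien-3-one | C=C[C@H](O)CCC(=O)C(C)=C | intermediate
11 | (3R)-6-methyl-5-oxohepta-1,6-dien-3-yl (2E,4S)-2,4-dimethyloct-2-enoate | C=C[C@H](OC(=O)/C(C)=C/[C@@H](C)CCCC)CCC(=O)C(C)=C | intermediate
12 | (1R)-3-methyl-4-oxocyclohex-2-en-1-yl (2E,4S)-2,4-dimethyloct-2-enoate | CC1=C[C@H](OC(=O)/C(C)=C/[C@@H](C)CCCC)CCC1=O | intermediate
13 | methyl vinyl ketone | CC(=O)C=C | starting material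
14 | 2-(tert-butyldimethylsilyloxy)buta-1,3-diene | C=CC(=C)O[Si](C)(C)C(C)(C)C | intermediate
15 | cis-fused Diels–Alder adduct (1β-acyloxy, 5β-Me, 10β-H, 4-one, C7=C8 TBS enol ether) | O=C1CC[C@@H](OC(=O)/C(C)=C/[C@@H](C)CCCC)[C@@H]2CC(O[Si](C)(C)C(C)(C)C)=CC[C@]12C | intermediate
16 | 4-(methoxymethylene) derivative of 15 (enol ether geometry unspecified) | COC=C1CC[C@@H](OC(=O)/C(C)=C/[C@@H](C)CCCC)[C@@H]2CC(O[Si](C)(C)C(C)(C)C)=CC[C@]12C | intermediate
17 | 7-allyl-8-ketone, cis-fused (C7 unspecified) | COC=C1CC[C@@H](OC(=O)/C(C)=C/[C@@H](C)CCCC)[C@@H]2CC(=O)C(CC=C)C[C@]12C | intermediate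
18 | 7-allyl-Δ9(10)-8-one, 4-methoxymethylene (C7 unspecified) | COC=C1CC[C@@H](OC(=O)/C(C)=C/[C@@H](C)CCCC)C2=CC(=O)C(CC=C)C[C@]12C | intermediate
19 | 1β-acyloxy-4β-formyl-5β-methyl-7α-allyl-Δ9(10)-8-one | O=C[C@H]1CC[C@@H](OC(=O)/C(C)=C/[C@@H](C)CCCC)C2=CC(=O)[C@H](CC=C)C[C@]12C | intermediate
20 | corresponding 4β-carboxylic acid | OC(=O)[C@H]1CC[C@@H](OC(=O)/C(C)=C/[C@@H](C)CCCC)C2=CC(=O)[C@H](CC=C)C[C@]12C | intermediate
21 | 7α-(2-oxoethyl) enone acid | OC(=O)[C@H]1CC[C@@H](OC(=O)/C(C)=C/[C@@H](C)CCCC)C2=CC(=O)[C@H](CC=O)C[C@]12C | intermediate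
22 | integric acid | C=C(C=O)[C@@H]1C[C@@]2(C)C(=CC1=O)[C@H](OC(=O)/C(C)=C/[C@@H](C)CCCC)CC[C@@H]2C(=O)O | target

## Totals and risks

Total steps: 19. Longest linear sequence: 14 (6 → 22 via steps 5–10 and 12–19; the branch from 1 via steps 1–4, 9, 10 and 12–19 is also 14).

Steps most likely to fail:

1. **Step 12 (Diels–Alder).** The α-methyl, γ-acyloxy enone is a sluggish dienophile that must form a quaternary centre, and the Lewis acid may degrade the diene or eliminate the ester. Fallback: make the cycloaddition intramolecular. Treat aldehyde 8 with Ph3P=CHCOCH3 and silylate to a 2-silyloxydiene on C10, add the isopropenyl ketone at the lactone carbon, and close both rings in one IMDA; the resulting C8=C9 silyl enol ether gives the enone by Saegusa oxidation.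
2. **Step 13 (Wittig at the neopentyl-type C4 ketone).** The ylide may only enolise the ketone or attack the ester. Fallback: abandon olefination; make the C3=C4 enol triflate (KHMDS, PhNTf2) and carbonylate it (Pd, CO, ROH). The C3=C4 enoate is then saturated by CuH conjugate reduction while C8 is held as a cross-conjugated silyl dienol ether. This requires a TBS ether at C1 and esterification with 5 after the reduction.
3. **Step 16 (C4 configuration).** It rests on kinetic α-face protonation, and the aldehyde can epimerise before oxidation. Fallback: give up kinetic control and use the 1,4-cis relationship. With a free 1β-OH (TBS series), equilibrate the C4 carboxyl epimers at the cis-fused stage into the bridged 1,4-lactone, which only the 1β,4β isomer can form, and reopen it before the side-chain esterification.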